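**Strategy.** Everything rests on opening the lactone of the target at O1–C2 and C3–C8, which leads back to a 3-phenylpropane-1,2-dione arm on C3a beside the free C7a hydroxyl. This exploits the fact that the carbon substituents on C3a and C5, flanking the C4 methoxy, are both C6–C3 units, so that the furanone ring (O1, C2, C3, C3a, C7a) with its exocyclic C8 is an oxidised, rearranged copy of the C5 3-phenylpropanoyl chain. In one operation the key step closes that ring, shifts benzyl from C2 to C3 and dehydrates to the Z-benzylidene. Its precursor is a hexasubstituted benzene with three adjacent hydroxyls, one methoxy, one 3-phenylpropanoyl and one 2-oxo-3-phenylpropanoyl arm.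

Key step: step 10

Remark: the target has no stereogenic centre, so only the Z geometry at C3=C8 has to be controlled and all transient sp3 centres are carried as racemates or diastereomer mixtures. The two arms are installed one after the other at different oxidation levels, and the pyrogallol stays MOM-protected through every oxidation, so no statistical mono-oxidation of a symmetric diketone is needed.

**Step 1**
Reactants: 1 3,4,5-trihydroxybenzaldehyde
Product: 2 3,4,5-tris(methoxymethoxy)benzaldehyde
Conditions: MOMCl (3.6 equiv), K2CO3, acetone, 0 °C to 50 °C, N2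
Reagents that add atoms: chloromethyl methyl ether, COCCl
Why: Williamson-type O-alkylation of the three phenoxides with the reactive α-chloro ether should be clean, and MOM is chosen because it directs the later ortho-lithiations and leaves under mild acid that spares a 1,2-dione.

**Step 2**
Reactants: 2 3,4,5-tris(methoxymethoxy)benzaldehyde
Product: 4 3,4,5-tris(methoxymethoxy)phenol, via aryl formate 3 (not isolated)
Conditions: mCPBA, CH2Cl2, 0 °C to rt; then K2CO3 (cat.), MeOH, rt
Reagents that add atoms: meta-chloroperoxybenzoic acid, O=C(OO)c1cccc(Cl)c1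
Why: Baeyer–Villiger (Dakin-type) oxidation, in which the electron-rich trialkoxyaryl group migrates in preference to hydride and the resulting formate is cleaved by transesterification with methanol.

**Step 3**
Reactants: 4 3,4,5-tris(methoxymethoxy)phenol
Product: 5 5-methoxy-1,2,3-tris(methoxymethoxy)benzene
Conditions: MeI, K2CO3, acetone, reflux
Reagents that add atoms: iodomethane, CI
Why: Williamson ether synthesis on the only free phenol fixes the future C4 methoxy and distinguishes it from the three MOM-masked pyrogallol oxygens.

**Step 4**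
Reactants: 5 5-methoxy-1,2,3-tris(methoxymethoxy)benzene; 6 3-phenylpropanal
Product: 8 1-[6-methoxy-2,3,4-tris(methoxymethoxy)phenyl]-3-phenylpropan-1-ol (racemic), via aryllithium 7 (not isolated)
Conditions: n-BuLi (1.1 equiv), THF, 0 °C; then 6, −78 °C to 0 °C; then AcOH
Reagents that add atoms: none
Why: Directed ortho-metalation, in which the two equivalent ring C–H positions each lie between OMe and OMOM and so give the same aryllithium, followed by 1,2-addition to the aldehyde at low temperature; the new carbinol centre is racemic and is erased in step 8.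

**Step 5**
Reactants: 9 3-phenylpropanoic acid
Product: 11 N-methoxy-N-methyl-3-phenylpropanamide, via acyl imidazole 10 (not isolated)
Conditions: CDI, CH2Cl2, rt; then MeNHOMe·HCl, rt
Reagents that add atoms: N,O-dimethylhydroxylamine hydrochloride, CNOC.Cl
Why: Weinreb amide formation by CDI activation and aminolysis of the acyl imidazole is a standard amide coupling.

**Step 6**
Reactants: 8 1-[6-methoxy-2,3,4-tris(methoxymethoxy)phenyl]-3-phenylpropan-1-ol; 11 N-methoxy-N-methyl-3-phenylpropanamide
Product: 13 1-[3-(1-hydroxy-3-phenylpropyl)-2-methoxy-4,5,6-tris(methoxymethoxy)phenyl]-3-phenylpropan-1-one (racemic), via dilithiated alkoxide 12 (not isolated)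
Conditions: n-BuLi (2.2 equiv), TMEDA, THF, −20 °C to 0 °C; then 11, −78 °C to 0 °C; then AcOH
Reagents that add atoms: none
Why: After O–H deprotonation the last ring C–H, again flanked by OMe and OMOM, is lithiated (directed ortho-metalation), and the Weinreb ketone synthesis stops at the ketone because the chelated tetrahedral adduct survives until the quench, so the two arms now differ in oxidation level (carbinol versus ketone).

**Step 7**
Reactants: 13 1-[3-(1-hydroxy-3-phenylpropyl)-2-methoxy-4,5,6-tris(methoxymethoxy)phenyl]-3-phenylpropan-1-one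
Product: 15 2-hydroxy-1-[3-(1-hydroxy-3-phenylpropyl)-2-methoxy-4,5,6-tris(methoxymethoxy)phenyl]-3-phenylpropan-1-one (diastereomer mixture), via dipotassium enolate 14 (not isolated)
Conditions: KHMDS (2.3 equiv), THF, −78 °C; then 3-phenyl-2-(phenylsulfonyl)oxaziridine, −78 °C; then AcOH
Reagents that add atoms: 3-phenyl-2-(phenylsulfonyl)oxaziridine (Davis oxaziridine), O=S(=O)(c1ccccc1)N1OC1c1ccccc1
Why: Davis oxidation, in which only the ketone arm has an enolisable α-CH2 and its potassium enolate should take up oxygen from the N-sulfonyloxaziridine to give the α-ketol; both sp3 centres are uncontrolled and are erased in step 8.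

**Step 8**
Reactants: 15 2-hydroxy-1-[3-(1-hydroxy-3-phenylpropyl)-2-methoxy-4,5,6-tris(methoxymethoxy)phenyl]-3-phenylpropan-1-one
Product: 16 1-[6-methoxy-2,3,4-tris(methoxymethoxy)-5-(3-phenylpropanoyl)phenyl]-3-phenylpropane-1,2-dione
Conditions: Dess–Martin periodinane (2.6 equiv), CH2Cl2, 0 °C to rt
Reagents that add atoms: none
Why: Dess–Martin oxidation should convert the benzylic carbinol into the 3-phenylpropanoyl ketone and the α-ketol (either acyloin regioisomer) into the 1,2-dione in one near-neutral operation that leaves the MOM ethers and the fully substituted arene untouched.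

**Step 9**
Reactants: 16 1-[6-methoxy-2,3,4-tris(methoxymethoxy)-5-(3-phenylpropanoyl)phenyl]-3-phenylpropane-1,2-dione
Product: 17 1-[2,3,4-trihydroxy-6-methoxy-5-(3-phenylpropanoyl)phenyl]-3-phenylpropane-1,2-dione
Conditions: 3 M aq HCl, MeOH/THF (degassed), 40 °C, Ar
Reagents that add atoms: none
Why: Acid-catalysed cleavage of the three aryl MOM acetals (transacetalisation to dimethoxymethane) should leave the dione, the ketone and the methyl ether intact; the product is expected to sit in ring–chain equilibrium with its cyclic hemiketal and is used at once under argon.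

**Step 10**
Reactants: 17 1-[2,3,4-trihydroxy-6-methoxy-5-(3-phenylpropanoyl)phenyl]-3-phenylpropane-1,2-dione
Product: 20 target, via cyclic hemiketal 18 (not isolated), via hydroxylactone 19 (not isolated)
Conditions: Et3N (1.5 equiv), degassed MeCN, Ar, 50 °C; then TsOH·H2O (20 mol %), PhMe, 90 °C
Reagents that add atoms: none
Why: Under mild base the C7a phenolate adds to the outer, benzyl-bearing carbonyl of the dione (O1–C2 bond) to give the 2-benzyl-2-hydroxybenzofuran-3-one 18, whose C2 alkoxide pushes benzyl onto the aryl-bound carbonyl carbon (C3–C8 bond) and so turns hemiketal plus ketone into lactone plus tertiary alcohol 19; TsOH then ionises this alcohol to a cation stabilised by the ortho and para ring oxygens, and loss of a benzylic proton gives the benzylidene. The closest known reaction type is the intramolecular benzilic ester (α-ketol, acyloin) rearrangement of a 1,2-diketone with a phenol as internal nucleophile, followed by E1 dehydration. The one ring is closed by 5-exo-trig addition of oxygen to a carbonyl group. No stereocentre survives (C2 of 18 and C3 of 19 are racemic and are erased), and the alkene geometry is set under equilibrating acid conditions, Z being favoured because the phenyl group avoids the C4 methoxy and lies on the side of the lactone carbonyl. The step needs site selectivity and a single migrating group: only the C7a hydroxyl is ortho to the dione arm and can form a five-membered hemiketal, only benzyl on C2 can shift, and the C5 ketone arm cannot reach the dione. Running the base stage before any strong acid keeps 18 from losing water towards the 2-benzylidene (aurone) series, and exclusion of oxygen protects the pyrogallol.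

**Compound list**

1 | 3,4,5-trihydroxybenzaldehyde | O=Cc1cc(O)c(O)c(O)c1 | starting material
2 | 3,4,5-tris(methoxymethoxy)benzaldehyde | O=Cc1cc(OCOC)c(OCOC)c(OCOC)c1 | intermediate
3 | 3,4,5-tris(methoxymethoxy)phenyl formate | O=COc1cc(OCOC)c(OCOC)c(OCOC)c1 | intermediate
4 | 3,4,5-tris(methoxymethoxy)phenol | Oc1cc(OCOC)c(OCOC)c(OCOC)c1 | intermediate
5 | 5-methoxy-1,2,3-tris(methoxymethoxy)benzene | COc1cc(OCOC)c(OCOC)c(OCOC)c1 | intermediate
6 | 3-phenylpropanal | O=CCCc1ccccc1 | starting material
7 | [6-methoxy-2,3,4-tris(methoxymethoxy)phenyl]lithium | [Li]c1c(OC)cc(OCOC)c(OCOC)c1OCOC | intermediate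
8 | 1-[6-methoxy-2,3,4-tris(methoxymethoxy)phenyl]-3-phenylpropan-1-ol (racemic) | OC(CCc1ccccc1)c1c(OC)cc(OCOC)c(OCOC)c1OCOC | intermediate
9 | 3-phenylpropanoic acid | O=C(O)CCc1ccccc1 | starting material
10 | 1-(imidazol-1-yl)-3-phenylpropan-1-one | O=C(CCc1ccccc1)n1ccnc1 | intermediate
11 | N-methoxy-N-methyl-3-phenylpropanamide | CON(C)C(=O)CCc1ccccc1 | intermediate
12 | lithium 1-[3-lithio-2-methoxy-4,5,6-tris(methoxymethoxy)phenyl]-3-phenylpropan-1-olate (racemic) | [Li]OC(CCc1ccccc1)c1c(OC)c([Li])c(OCOC)c(OCOC)c1OCOC | intermediate
13 | 1-[3-(1-hydroxy-3-phenylpropyl)-2-methoxy-4,5,6-tris(methoxymethoxy)phenyl]-3-phenylpropan-1-one (racemic) | OC(CCc1ccccc1)c1c(OC)c(C(=O)CCc2ccccc2)c(OCOC)c(OCOC)c1OCOC | intermediate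
14 | dipotassium alkoxide enolate of 13 (Z enolate expected, geometry immaterial) | [K]OC(CCc1ccccc1)c1c(OC)c(/C(O[K])=C/Cc2ccccc2)c(OCOC)c(OCOC)c1OCOC | intermediate
15 | 2-hydroxy-1-[3-(1-hydroxy-3-phenylpropyl)-2-methoxy-4,5,6-tris(methoxymethoxy)phenyl]-3-phenylpropan-1-one (diastereomer mixture) | OC(CCc1ccccc1)c1c(OC)c(C(=O)C(O)Cc2ccccc2)c(OCOC)c(OCOC)c1OCOC | intermediate
16 | 1-[6-methoxy-2,3,4-tris(methoxymethoxy)-5-(3-phenylpropanoyl)phenyl]-3-phenylpropane-1,2-dione | COc1c(C(=O)CCc2ccccc2)c(OCOC)c(OCOC)c(OCOC)c1C(=O)C(=O)Cc1ccccc1 | intermediate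
17 | 1-[2,3,4-trihydroxy-6-methoxy-5-(3-phenylpropanoyl)phenyl]-3-phenylpropane-1,2-dione | COc1c(C(=O)CCc2ccccc2)c(O)c(O)c(O)c1C(=O)C(=O)Cc1ccccc1 | intermediate
18 | 2-benzyl-2,6,7-trihydroxy-4-methoxy-5-(3-phenylpropanoyl)-1-benzofuran-3(2H)-one (racemic) | COc1c(C(=O)CCc2ccccc2)c(O)c(O)c2OC(O)(Cc3ccccc3)C(=O)c12 | intermediate
19 | 3-benzyl-3,6,7-trihydroxy-4-methoxy-5-(3-phenylpropanoyl)-1-benzofuran-2(3H)-one (racemic) | COc1c(C(=O)CCc2ccccc2)c(O)c(O)c2OC(=O)C(O)(Cc3ccccc3)c12 | intermediate
20 | (3Z)-3-benzylidene-6,7-dihydroxy-4-methoxy-5-(3-phenylpropanoyl)-1-benzofuran-2(3H)-one | COc1c(C(=O)CCc2ccccc2)c(O)c(O)c2c1/C(=C/c1ccccc1)C(=O)O2 | target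

**Step count.** Total: 10 steps. Longest linear sequence: 9 steps (steps 1–4 and 6–10, from 1); step 5 is a one-step branch.

**Steps most likely to fail**

Step 10. The benzyl 1,2-shift may stall at the enolised dione or hemiketal stage, or may be outrun by loss of water from the hemiketal towards the aurone series or by reversible oxa-Michael closure to a dihydroflavonol. The fallback moves the rearrangement to the protected stage and uses external hydroxide. It sets out from 16, which is treated with KOH in aqueous dioxane at 60 °C under argon (classical benzilic acid rearrangement, either migration mode giving the same acid) and acidified to give 2-hydroxy-2-[6-methoxy-2,3,4-tris(methoxymethoxy)-5-(3-phenylpropanoyl)phenyl]-3-phenylpropanoic acid F1. HCl in MeOH/THF then removes the MOM groups, and the ortho phenol lactonises onto the acid. The route is rejoined at 19, which is dehydrated with TsOH in toluene to 20.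

Step 7. Enolisation of the hindered ketone next to a potassium alkoxide may be incomplete, or the enolate may be captured by the sulfonylimine released from the oxidant. The fallback buys the α-oxygen with the building block instead of installing it by enolate oxidation. It sets out from 8. Commercial methyl 2-hydroxy-3-phenylpropanoate is converted with MeNHOMe·HCl and i-PrMgCl into 2-hydroxy-N-methoxy-N-methyl-3-phenylpropanamide F2, and silylation (TBSCl, imidazole, DMF) gives 2-[tert-butyl(dimethyl)silyl]oxy-N-methoxy-N-methyl-3-phenylpropanamide F3. The dianion 12, generated from 8 as in step 6, is acylated with F3 to give 2-[tert-butyl(dimethyl)silyl]oxy-1-[3-(1-hydroxy-3-phenylpropyl)-2-methoxy-4,5,6-tris(methoxymethoxy)phenyl]-3-phenylpropan-1-one F4. Buffered TBAF in THF removes the silyl group, and the route is rejoined at 15.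

Step 6. Deprotonation of the crowded, alkoxide-bearing arene may be incomplete or misdirected (aggregation, attack on a MOM methylene), returning 8. The fallback generates the same organometallic by halogen–metal exchange instead of deprotonation. It sets out from 8, which is brominated at its only free ring position with NBS in MeCN at 0 °C to give 1-[3-bromo-2-methoxy-4,5,6-tris(methoxymethoxy)phenyl]-3-phenylpropan-1-ol F5. n-BuLi (2.1 equiv, THF, −78 °C) first removes the hydroxyl proton and then exchanges bromine for lithium to give 12. Acylation with 11 rejoins the route at 13.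

**Further compounds**

F1 | step 10 | 2-hydroxy-2-[6-methoxy-2,3,4-tris(methoxymethoxy)-5-(3-phenylpropanoyl)phenyl]-3-phenylpropanoic acid (racemic) | COc1c(C(=O)CCc2ccccc2)c(OCOC)c(OCOC)c(OCOC)c1C(O)(Cc1ccccc1)C(=O)O
F2 | step 7 | 2-hydroxy-N-methoxy-N-methyl-3-phenylpropanamide (racemic) | CON(C)C(=O)C(O)Cc1ccccc1
F3 | step 7 | 2-[tert-butyl(dimethyl)silyl]oxy-N-methoxy-N-methyl-3-phenylpropanamide (racemic) | CON(C)C(=O)C(O[Si](C)(C)C(C)(C)C)Cc1ccccc1
F4 | step 7 | 2-[tert-butyl(dimethyl)silyl]oxy-1-[3-(1-hydroxy-3-phenylpropyl)-2-methoxy-4,5,6-tris(methoxymethoxy)phenyl]-3-phenylpropan-1-one (diastereomer mixture) | OC(CCc1ccccc1)c1c(OC)c(C(=O)C(O[Si](C)(C)C(C)(C)C)Cc2ccccc2)c(OCOC)c(OCOC)c1OCOC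
F5 | step 6 | 1-[3-bromo-2-methoxy-4,5,6-tris(methoxymethoxy)phenyl]-3-phenylpropan-1-ol (racemic) | OC(CCc1ccccc1)c1c(OC)c(Br)c(OCOC)c(OCOC)c1OCOC
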